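**Retrosynthetic overview**
1. Only the γ-lactone has to be made. It is closed last, as in lignan biosynthesis, by dehydrogenating an 8–8′-linked 9,9′-diol: allylic C9–OH → enal → lactol → lactone.
2. The unprotected (R,E)-seco-diol comes from one global LiAlH4 reduction of an imide/methyl enoate that carries two aryl pivalates.
3. The C8′–C7′ bond and the only stereocentre come from auxiliary-controlled benzylation of the extended imide enolate with a vanillyl bromide.
4. The E C7=C8 bond and the C9–C8–C8′–C9′ backbone come from a Stobbe condensation of 3-hydroxy-4,5-dimethoxybenzaldehyde with dimethyl succinate.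
5. Ring order: both arenes are bought; the lactone is formed in the final step.

Assumption: the presumed biosynthesis is the lignan pathway in which an 8–8′-linked 9,9′-diol is dehydrogenated via the lactol to the γ-lactone (lignan numbering: C7–C9 on the ring-A unit, C7′–C9′ on the ring-B unit).

**Step 1**
Reactants: 1 3-hydroxy-4,5-dimethoxybenzaldehyde; 2 dimethyl succinate
Product: 3 (E)-4-(3-hydroxy-4,5-dimethoxyphenyl)-3-(methoxycarbonyl)but-3-enoic acid
Conditions: NaOMe (3 equiv), MeOH, reflux; then 2 M HCl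
Reagents that add atoms: none
Why: Stobbe condensation: the succinate enolate adds to the aldehyde, the alkoxide lactonises onto the second ester and E1cB opening of the paraconate gives the half-ester with the free acid on the CH2 arm and the favoured E alkene (aryl trans to CO2Me); the meta-phenoxide only costs one extra equivalent of base.

**Step 2**
Reactants: 3 (E)-4-(3-hydroxy-4,5-dimethoxyphenyl)-3-(methoxycarbonyl)but-3-enoic acid; 4 (R)-4-benzyl-2-oxazolidinone
Product: 6 (R)-4-benzyl-3-[(E)-4-(3,4-dimethoxy-5-pivaloyloxyphenyl)-3-(methoxycarbonyl)but-3-enoyl]oxazolidin-2-one, via mixed pivalic anhydride 5 (not isolated)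
Conditions: PivCl (2.2 equiv), Et3N (3.5 equiv), THF, −20 → 0 °C; then LiCl (1.2 equiv), 4, 0 °C → rt
Reagents that add atoms: pivaloyl chloride, CC(C)(C)C(=O)Cl
Why: Mixed-anhydride N-acylation of an Evans oxazolidinone (LiCl/Et3N): one equivalent of PivCl activates the acid, the second caps the phenol as a hindered aryl pivalate that cannot be O-benzylated in step 5 and is removed in step 6; no stereocentre is formed.

**Step 3**
Reactants: 7 4-hydroxy-3-methoxybenzyl alcohol (vanillyl alcohol)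
Product: 8 4-(hydroxymethyl)-2-methoxyphenyl 2,2-dimethylpropanoate
Conditions: PivCl (1.05 equiv), NaOH (1.0 equiv), H2O/CH2Cl2, Bu4NHSO4 (cat.), 0 °C
Reagents that add atoms: pivaloyl chloride, CC(C)(C)C(=O)Cl
Why: Schotten–Baumann acylation: under aqueous NaOH only the phenoxide is acylated, the neutral benzylic alcohol is not.

**Step 4**
Reactants: 8 4-(hydroxymethyl)-2-methoxyphenyl 2,2-dimethylpropanoate
Product: 9 4-(bromomethyl)-2-methoxyphenyl 2,2-dimethylpropanoate
Conditions: PBr3 (0.4 equiv), CH2Cl2, 0 °C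
Reagents that add atoms: phosphorus tribromide, BrP(Br)Br
Why: PBr3 bromination (SN2 displacement of the benzylic phosphite ester by bromide); the hindered aryl pivalate is not touched.

**Step 5**
Reactants: 6 (R)-4-benzyl-3-[(E)-4-(3,4-dimethoxy-5-pivaloyloxyphenyl)-3-(methoxycarbonyl)but-3-enoyl]oxazolidin-2-one; 9 4-(bromomethyl)-2-methoxyphenyl 2,2-dimethylpropanoate
Product: 11 (R)-4-benzyl-3-[(2R,3E)-4-(3,4-dimethoxy-5-pivaloyloxyphenyl)-3-(methoxycarbonyl)-2-(3-methoxy-4-pivaloyloxybenzyl)but-3-enoyl]oxazolidin-2-one, via sodium (Z)-enolate 10 (not isolated)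
Conditions: NaHMDS (1.1 equiv), THF, −78 °C; then 9 (1.5 equiv), −78 → −40 °C
Reagents that add atoms: none
Why: Evans asymmetric alkylation: the chelated (Z)-sodium enolate 10 is attacked at its α-carbon on the face opposite the C4 benzyl group of the (R)-auxiliary, which gives (R) at C8′ (priorities C9′ > C8 > C7′), and the arylidene keeps its E geometry; the major diastereomer is purified here.

**Step 6**
Reactants: 11 (R)-4-benzyl-3-[(2R,3E)-4-(3,4-dimethoxy-5-pivaloyloxyphenyl)-3-(methoxycarbonyl)-2-(3-methoxy-4-pivaloyloxybenzyl)but-3-enoyl]oxazolidin-2-one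
Product: 12 (2E,3R)-2-[(3-hydroxy-4,5-dimethoxyphenyl)methylidene]-3-[(4-hydroxy-3-methoxyphenyl)methyl]butane-1,4-diol
Conditions: LiAlH4 (5 equiv), THF, −20 → 0 °C; aq. Rochelle salt
Reagents that add atoms: none
Why: LiAlH4 hydride reduction: the N-acyloxazolidinone is cleaved to the C9′ primary alcohol, the α-branched cinnamate is reduced 1,2 to the allylic C9 alcohol and both aryl pivalates are removed in the same operation; C8′ is no longer α to a carbonyl and cannot epimerise.

**Step 7**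
Reactants: 12 (2E,3R)-2-[(3-hydroxy-4,5-dimethoxyphenyl)methylidene]-3-[(4-hydroxy-3-methoxyphenyl)methyl]butane-1,4-diol
Product: 15 (3E,4R)-3-[(3-hydroxy-4,5-dimethoxyphenyl)methylidene]-4-[(4-hydroxy-3-methoxyphenyl)methyl]oxolan-2-one, via hydroxy-enal 13 (not isolated), via lactol 14 (not isolated)
Conditions: activated MnO2 (20 equiv), acetone, rt, dark
Reagents that add atoms: none
Why: Chemoselective allylic oxidation/oxidative lactonisation: MnO2 dehydrogenates only the allylic C9–OH to enal 13, the C9′–OH closes to the allylic lactol 14 and a second dehydrogenation gives the lactone (the diol → lactol → lactone order of the biosynthetic dehydrogenase), so the carbonyl ends at C9 while the saturated C9′–OH, the C8′ centre and the E alkene are untouched.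

**Compound list**
1 | 3-hydroxy-4,5-dimethoxybenzaldehyde | COc1cc(C=O)cc(O)c1OC | starting material
2 | dimethyl succinate | COC(=O)CCC(=O)OC | starting material
3 | (E)-4-(3-hydroxy-4,5-dimethoxyphenyl)-3-(methoxycarbonyl)but-3-enoic acid | COC(=O)/C(CC(=O)O)=C/c1cc(O)c(OC)c(OC)c1 | intermediate
4 | (R)-4-benzyl-2-oxazolidinone | O=C1N[C@H](Cc2ccccc2)CO1 | starting material
5 | mixed pivalic anhydride of the O-pivaloylated half-ester | COC(=O)/C(CC(=O)OC(=O)C(C)(C)C)=C/c1cc(OC(=O)C(C)(C)C)c(OC)c(OC)c1 | intermediate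
6 | (R)-4-benzyl-3-[(E)-4-(3,4-dimethoxy-5-pivaloyloxyphenyl)-3-(methoxycarbonyl)but-3-enoyl]oxazolidin-2-one | COC(=O)/C(CC(=O)N1[C@H](Cc2ccccc2)COC1=O)=C/c1cc(OC(=O)C(C)(C)C)c(OC)c(OC)c1 | intermediate
7 | 4-hydroxy-3-methoxybenzyl alcohol (vanillyl alcohol) | OCc1ccc(O)c(OC)c1 | starting material
8 | 4-(hydroxymethyl)-2-methoxyphenyl 2,2-dimethylpropanoate | CC(C)(C)C(=O)Oc1ccc(CO)cc1OC | intermediate
9 | 4-(bromomethyl)-2-methoxyphenyl 2,2-dimethylpropanoate | CC(C)(C)C(=O)Oc1ccc(CBr)cc1OC | intermediate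
10 | sodium (Z)-enolate of 6 | COC(=O)/C(/C=C(\[O-])N1[C@H](Cc2ccccc2)COC1=O)=C/c1cc(OC(=O)C(C)(C)C)c(OC)c(OC)c1.[Na+] | intermediate
11 | (R)-4-benzyl-3-[(2R,3E)-4-(3,4-dimethoxy-5-pivaloyloxyphenyl)-3-(methoxycarbonyl)-2-(3-methoxy-4-pivaloyloxybenzyl)but-3-enoyl]oxazolidin-2-one | COC(=O)/C(=C/c1cc(OC(=O)C(C)(C)C)c(OC)c(OC)c1)[C@@H](Cc1ccc(OC(=O)C(C)(C)C)c(OC)c1)C(=O)N1[C@H](Cc2ccccc2)COC1=O | intermediate
12 | (2E,3R)-2-[(3-hydroxy-4,5-dimethoxyphenyl)methylidene]-3-[(4-hydroxy-3-methoxyphenyl)methyl]butane-1,4-diol | OC/C(=C/c1cc(O)c(OC)c(OC)c1)[C@H](CO)Cc1ccc(O)c(OC)c1 | intermediate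
13 | (2E,3R)-4-hydroxy-2-[(3-hydroxy-4,5-dimethoxyphenyl)methylidene]-3-[(4-hydroxy-3-methoxyphenyl)methyl]butanal | O=C/C(=C/c1cc(O)c(OC)c(OC)c1)[C@H](CO)Cc1ccc(O)c(OC)c1 | intermediate
14 | (3E,4R)-3-[(3-hydroxy-4,5-dimethoxyphenyl)methylidene]-4-[(4-hydroxy-3-methoxyphenyl)methyl]oxolan-2-ol (both anomers) | COc1cc(C[C@H]2COC(O)/C2=C/c2cc(O)c(OC)c(OC)c2)ccc1O | intermediate
15 | (3E,4R)-3-[(3-hydroxy-4,5-dimethoxyphenyl)methylidene]-4-[(4-hydroxy-3-methoxyphenyl)methyl]oxolan-2-one | COc1cc(C[C@H]2COC(=O)/C2=C/c2cc(O)c(OC)c(OC)c2)ccc1O | target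

**Step count and risks**
Total step count: 7. Longest linear sequence: 5 steps (1 → 2 → 5 → 6 → 7).

The three steps most likely to fail:

Step 7, the dehydrogenative lactonisation on the unprotected bis-phenol, may suffer phenol oxidation by MnO2 or stall at the lactol. The fallback masks the phenols first and sets out from 12. Ac2O (2.1 equiv) with aqueous NaOH at 0 °C acylates only the phenoxides and gives (2E,3R)-2-[(3-acetoxy-4,5-dimethoxyphenyl)methylidene]-3-[(4-acetoxy-3-methoxyphenyl)methyl]butane-1,4-diol F4. MnO2 then gives the lactone (3E,4R)-3-[(3-acetoxy-4,5-dimethoxyphenyl)methylidene]-4-[(4-acetoxy-3-methoxyphenyl)methyl]oxolan-2-one F5. K2CO3 in MeOH removes both acetates and the sequence comes back at 15.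

Step 5, the alkylation of the hindered cross-conjugated dienolate, may be slow, may give γ-alkylation, or may erode the E geometry. The fallback replaces auxiliary control by resolution and sets out from 3 (with 9). The trilithio species of 3 (LDA, 3.2 equiv, THF, −78 °C) is alkylated with 9 to give racemic (E)-4-(3-hydroxy-4,5-dimethoxyphenyl)-3-(methoxycarbonyl)-2-(3-methoxy-4-pivaloyloxybenzyl)but-3-enoic acid F1. Crystallisation of its salt with the enantiomer of 1-phenylethylamine that gives the less soluble salt of the (R)-acid (chosen by screening) delivers (2R,3E)-4-(3-hydroxy-4,5-dimethoxyphenyl)-3-(methoxycarbonyl)-2-(3-methoxy-4-pivaloyloxybenzyl)but-3-enoic acid F2. LiAlH4 reduction of F2 (acid, ester and pivalate) comes back at 12.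

Step 6, the LiAlH4 reduction, may give conjugate reduction of the enoate or of the transient arylidene lactone. The fallback closes the ring by acyl transfer instead of dehydrogenation and sets out from 11. LiBH4 (THF/MeOH, 0 °C) reduces only the imide; the C9′ alkoxide closes onto the methyl enoate (cat. TsOH if needed). This gives (3E,4R)-3-[(3,4-dimethoxy-5-pivaloyloxyphenyl)methylidene]-4-[(3-methoxy-4-pivaloyloxyphenyl)methyl]oxolan-2-one F3; any partly depivaloylated material converges in the next operation. K2CO3 in MeOH removes the pivalates and the sequence comes back at 15, bypassing 12 and step 7.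

**Further compounds**
F1 | step 5 | racemic (E)-4-(3-hydroxy-4,5-dimethoxyphenyl)-3-(methoxycarbonyl)-2-(3-methoxy-4-pivaloyloxybenzyl)but-3-enoic acid | COC(=O)/C(=C/c1cc(O)c(OC)c(OC)c1)C(Cc1ccc(OC(=O)C(C)(C)C)c(OC)c1)C(=O)O
F2 | step 5 | (2R,3E)-4-(3-hydroxy-4,5-dimethoxyphenyl)-3-(methoxycarbonyl)-2-(3-methoxy-4-pivaloyloxybenzyl)but-3-enoic acid | COC(=O)/C(=C/c1cc(O)c(OC)c(OC)c1)[C@@H](Cc1ccc(OC(=O)C(C)(C)C)c(OC)c1)C(=O)O
F3 | step 6 | (3E,4R)-3-[(3,4-dimethoxy-5-pivaloyloxyphenyl)methylidene]-4-[(3-methoxy-4-pivaloyloxyphenyl)methyl]oxolan-2-one | COc1cc(C[C@H]2COC(=O)/C2=C/c2cc(OC(=O)C(C)(C)C)c(OC)c(OC)c2)ccc1OC(=O)C(C)(C)C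
F4 | step 7 | (2E,3R)-2-[(3-acetoxy-4,5-dimethoxyphenyl)methylidene]-3-[(4-acetoxy-3-methoxyphenyl)methyl]butane-1,4-diol | OC/C(=C/c1cc(OC(C)=O)c(OC)c(OC)c1)[C@H](CO)Cc1ccc(OC(C)=O)c(OC)c1
F5 | step 7 | (3E,4R)-3-[(3-acetoxy-4,5-dimethoxyphenyl)methylidene]-4-[(4-acetoxy-3-methoxyphenyl)methyl]oxolan-2-one | COc1cc(C[C@H]2COC(=O)/C2=C/c2cc(OC(C)=O)c(OC)c(OC)c2)ccc1OC(C)=O
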